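**Plan**

1. Labels used here: cyclohexene C1(Et, dienyl)–C2=C3(Me)–C3a(H)–C6a(H)–C7(Me, CO2H); cyclopentene C3a–C4(Me)–C5=C6(Me)–C6a.
2. Retrosynthetic cuts, in order: the dienyl branch (two olefinations of a C1 formyl group); C5=C6 (ring-closing metathesis); C6a–C7 (intramolecular palladium allylic alkylation of a lactone enolate); C3a–C4 (Ireland–Claisen); C3–C3a and C3–Me (two Negishi couplings on a 1,1-dibromoalkene).
3. Enabling feature: the CO2H on C7 and the branch on C1 are cis on the cyclohexene, so they are carried as one temporary γ-lactone acetal ring, C7–C(=O)–O–CH(OR*)–C1, whose enolate carbon is C7. C6a is allylic to C6 and is made as the substituted terminus of a 2-methyl-π-allyl unit.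
4. Forward order: lactone with C1 → open chain with C3a/C4 → cyclohexene (step 14) → cyclopentene (step 15) → lactone opened → dienyl side chain.
5. Stereochemistry: C1 from conjugate addition anti to a (+)-menthyl acetal; C3a/C4 from (S,E)-pent-3-en-2-ol through a chair Ireland–Claisen; C7 from the forced cis fusion of the lactone; C6a from a chair transition state (trans to C3a).

Key step: step 14

Remark: (S,E)-pent-3-en-2-ol is taken as a purchasable chiral alcohol (otherwise from the commercial racemate by lipase resolution). "Menthyloxy" always means the ether of (+)-menthol 4. The lactone α-carbon (later C7) is carried as an epimer mixture until it is enolized in step 14.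

**Route**

Step 1
Reactants: 1 butanal; 2 glyoxylic acid (as monohydrate)
Product: 3 4-ethyl-5-hydroxyfuran-2(5H)-one
Conditions: morpholine hydrochloride, dioxane/H2O, reflux
Reagents that add atoms: none
Why: Amine-mediated aldol condensation of the aldehyde α-carbon with glyoxylic acid, dehydration and lactol closure is the standard entry to 4-alkyl-5-hydroxybutenolides (pseudoacids); C5 is a racemic hemiacetal carbon at this stage.

Step 2
Reactants: 3 4-ethyl-5-hydroxyfuran-2(5H)-one; 4 (+)-menthol
Product: 5 (5S)-4-ethyl-5-(menthyloxy)furan-2(5H)-one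
Conditions: p-TsOH (cat.), toluene, reflux, Dean–Stark; crystallization, mother liquor re-equilibrated with acid
Reagents that add atoms: none
Why: Acid-catalysed pseudoester (acetal) formation is reversible at C5, so crystallization is expected to draw the mixture into the (5S) diastereomer, the enantiomeric counterpart of the well-behaved crystalline menthyloxybutenolide series, and this centre then controls C1.

Step 3
Reactants: 5 (5S)-4-ethyl-5-(menthyloxy)furan-2(5H)-one
Product: 7 (4R,5S)-4-ethyl-5-(menthyloxy)-4-vinyldihydrofuran-2(3H)-one, via silyl ketene acetal 6 (not isolated)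
Conditions: CH2=CHMgBr, CuBr·SMe2 (10 mol%), Me3SiCl, THF, −78 to −40 °C; aq. NH4Cl
Reagents that add atoms: vinylmagnesium bromide, C=C[Mg]Br
Why: Copper-catalysed, chlorosilane-accelerated conjugate addition of the vinyl Grignard reagent to the β-ethyl butenolide builds the quaternary carbon (later C1), the vinyl group entering anti to the neighbouring menthyloxy group.

Step 4
Reactants: 7 (4R,5S)-4-ethyl-5-(menthyloxy)-4-vinyldihydrofuran-2(3H)-one
Product: 9 (4S,5S)-4-ethyl-3-methyl-5-(menthyloxy)-4-vinyldihydrofuran-2(3H)-one (C3 epimers), via lithium enolate 8 (not isolated)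
Conditions: LDA, THF, −78 °C; MeI, −78 to −20 °C
Reagents that add atoms: iodomethane, CI
Why: Lactone enolate alkylation installs the future C7 methyl group; the new α-centre is formed unselectively, which does not matter because it is enolized again in step 14.

Step 5
Reactants: 9 methyl lactone
Product: 11 (2S,3R)-3-ethyl-4-methyl-2-(menthyloxy)-5-oxotetrahydrofuran-3-carbaldehyde (C4 epimers), via ozonide 10 (not isolated)
Conditions: O3, CH2Cl2, −78 °C; PPh3, −78 to 23 °C
Reagents that add atoms: ozone, [O-][O+]=O
Why: Ozonolysis of the only alkene with reductive work-up gives a non-enolizable neopentyl aldehyde (later C2), so the quaternary centre cannot be scrambled.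

Step 6
Reactants: 11 aldehyde
Product: 12 (4R,5S)-4-(2,2-dibromovinyl)-4-ethyl-3-methyl-5-(menthyloxy)dihydrofuran-2(3H)-one (C3 epimers)
Conditions: CBr4, PPh3, CH2Cl2, 0 °C
Reagents that add atoms: carbon tetrabromide, BrC(Br)(Br)Br
Why: Ramirez dibromo-olefination (first stage of the Corey–Fuchs sequence) works on hindered non-enolizable aldehydes and leaves the lactone acetal intact.

Step 7
Reactants: 12 dibromoalkene
Product: 13 (4R,5S)-4-[(Z)-2-bromoprop-1-enyl]-4-ethyl-3-methyl-5-(menthyloxy)dihydrofuran-2(3H)-one (C3 epimers)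
Conditions: MeZnCl, PdCl2(DPEphos) (5 mol%), THF, 0 to 23 °C
Reagents that add atoms: methylzinc chloride, C[Zn]Cl
Why: Negishi coupling of a 1,1-dibromoalkene occurs selectively at the bromine trans to the carbon substituent, so the methyl ends up trans and the remaining bromine cis to the quaternary carbon, which fixes the later cis (Z) C2=C3 geometry.

Step 8
Reactants: 14 (S,E)-pent-3-en-2-ol
Product: 15 (2S,3E)-pent-3-en-2-yl bromoacetate
Conditions: BrCH2COBr, pyridine, CH2Cl2, 0 °C
Reagents that add atoms: bromoacetyl bromide, BrCC(=O)Br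
Why: O-Acylation of the secondary allylic alcohol proceeds with retention at the carbinol centre.

Step 9
Reactants: 13 (Z)-bromoalkene; 15 (2S,3E)-pent-3-en-2-yl bromoacetate
Product: 17 (2S,3E)-pent-3-en-2-yl (Z)-3-methyl-4-(lactone-4-yl)but-3-enoate, via zinc enolate 16 (not isolated)
Conditions: Zn dust (Me3SiCl-activated), THF, 23 °C; then 13, Pd[P(tBu)3]2 (5 mol%), THF, 23 to 45 °C
Reagents that add atoms: none
Why: Negishi-type coupling of a Reformatsky reagent with an alkenyl bromide proceeds with retention of alkene geometry and tolerates the lactone, giving the β,γ-unsaturated ester with its CH2 (later C3a) cis to the quaternary carbon.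

Step 10
Reactants: 17 allylic ester
Product: 20 (2R,3R,4E)-3-methyl-2-[(Z)-1-(lactone-4-yl)prop-1-en-2-yl]hex-4-enoic acid, via silyl ketene acetal 18 (not isolated), via trimethylsilyl ester 19 (not isolated)
Conditions: LDA (1.05 equiv), THF/DMPU, −78 °C; Me3SiCl; −78 to 40 °C; aq. citric acid
Reagents that add atoms: none
Why: Ireland–Claisen rearrangement: the doubly activated CH2 is deprotonated in preference to the hindered lactone α-CH, and the ketene acetal with the alkenyl group cis to OSiMe3 rearranges through a chair with the carbinol methyl equatorial, so the (S)-carbinol centre is relayed into the syn (R,R) pair C3a/C4 and the new propenyl group is E.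

Step 11
Reactants: 20 acid
Product: 22 isopropenyl ketone (C6a carbonyl), via acid chloride 21 (not isolated)
Conditions: 1-chloro-N,N,2-trimethylprop-1-en-1-amine, CH2Cl2, 0 °C; then CH2=C(Me)MgBr (1.05 equiv), Fe(acac)3 (3 mol%), THF, −78 °C
Reagents that add atoms: isopropenylmagnesium bromide, CC(=C)[Mg]Br
Why: Neutral acid chloride formation followed by iron-catalysed acylation of the Grignard reagent at −78 °C should give the ketone faster than the lactone is attacked or the C3a centre is enolized.

Step 12
Reactants: 22 isopropenyl ketone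
Product: 23 allylic alcohol (carbinol epimers at C6a)
Conditions: NaBH4, CeCl3·7H2O, MeOH, −40 °C
Reagents that add atoms: none
Why: Luche 1,2-reduction of the enone spares the lactone; the carbinol epimer mixture is irrelevant because this carbon becomes a π-allyl terminus in step 14.

Step 13
Reactants: 23 allylic alcohol
Product: 24 allylic methyl carbonate
Conditions: ClCO2Me, pyridine, DMAP (cat.), CH2Cl2, 0 °C
Reagents that add atoms: methyl chloroformate, COC(=O)Cl
Why: Carbonate formation turns the allylic alcohol into a leaving group that zerovalent palladium can ionize.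

Step 14
Reactants: 24 allylic methyl carbonate
Product: 26 cis-fused lactone–cyclohexene with isopropenyl on C6a, via lithium enolate 25 (not isolated)
Conditions: LDA (1.05 equiv), THF, −78 °C; then Pd2(dba)3 (2.5 mol%), dppf (6 mol%), THF, −78 to 23 °C
Reagents that add atoms: none
Why: Deprotonation gives the lithium enolate of the γ-lactone (C7 is its α-carbon); zerovalent palladium ionizes the allylic carbonate (loss of CO2 and methoxide) to a 2-methyl-π-allyl complex whose substituted terminus is C6a, and the enolate carbon attacks that terminus, so the C6a–C7 bond and the cyclohexene form in one event and an isopropenyl group is left on C6a. The closest known reaction type is the Tsuji–Trost allylation of preformed lithium enolates of lactones and ketones, here run intramolecularly. The ring closes in the 6-exo mode, attack at the proximal allyl terminus being preferred over the eight-membered alternative at the CH2 terminus. The quaternary centre C7 is controlled by the temporary lactone ring: the tether leaves from the neighbouring lactone carbon C1, so only a cis-fused lactone/cyclohexene can form, which places the C7 methyl cis to the C1 ethyl. C6a is controlled by a chair-like transition state with the allyl unit and the C3a side chain both equatorial (H on C6a anti to H on C3a), since the epimeric arrangement would put the allyl unit 1,3-diaxial to the lactone CH(OR) arm on C1; both carbinol epimers of 24 converge because the π-allyl faces interconvert through the unsubstituted terminus. The step needs chemoselective enolization and C- rather than O-allylation, secured by the lactone α-CH being the only acidic C–H and by the geometric preference for the six-membered ring.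

Step 15
Reactants: 26 cis-fused lactone–cyclohexene
Product: 27 menthyl lactone acetal of the trans-fused hydrindadiene core
Conditions: second-generation Hoveyda–Grubbs catalyst (5 mol%), toluene, 80 °C
Reagents that add atoms: none
Why: Ring-closing metathesis between the isopropenyl and propenyl groups (loss of propene) closes the trisubstituted cyclopentene; the two groups are already trans on the cyclohexene, so the trans ring fusion is locked in rather than created.

Step 16
Reactants: 27 lactone acetal
Product: 28 formyl acid (open form of the hydroxy-lactone pseudoacid)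
Conditions: 1 M HCl, THF, 50 °C
Reagents that add atoms: water, O
Why: Acid hydrolysis of the lactone acetal removes the menthyl auxiliary and opens the temporary ring, releasing the C7 carboxylic acid and the C1 aldehyde at once without touching any stereocentre.

Step 17
Reactants: 28 formyl acid; 29 2-(triphenylphosphoranylidene)propanal
Product: 30 (E)-2-methyl enal acid
Conditions: 29 (3 equiv), toluene, 100 °C
Reagents that add atoms: none
Why: Wittig reaction of the stabilized α-methyl ylide with the aldehyde (ring-opened) form of the pseudoacid should give the (E)-trisubstituted enal selectively.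

Step 18
Reactants: 30 enal acid; 31 diethyl benzylphosphonate
Product: 32 CNP0103503.1
Conditions: NaH (3 equiv), THF, 0 to 23 °C; dilute aq. HCl work-up
Reagents that add atoms: none
Why: Horner–Wadsworth–Emmons reaction of the benzylphosphonate anion with the enal gives the (E)-styryl double bond and hence the (E,E)-diene, the carboxylate being inert and protonated on work-up.

**Compound list**

1 | butanal | CCCC=O | starting material
2 | glyoxylic acid (monohydrate used) | O=CC(=O)O | starting material
3 | 4-ethyl-5-hydroxyfuran-2(5H)-one (racemic at C5) | CCC1=CC(=O)OC1O | intermediate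
4 | (+)-menthol, (1S,2R,5S)-2-isopropyl-5-methylcyclohexan-1-ol | CC(C)[C@H]1CC[C@H](C)C[C@@H]1O | starting material
5 | (5S)-4-ethyl-5-{[(1S,2R,5S)-2-isopropyl-5-methylcyclohexyl]oxy}furan-2(5H)-one | CCC1=CC(=O)O[C@@H]1O[C@H]2C[C@@H](C)CC[C@@H]2C(C)C | intermediate
6 | O-trimethylsilyl ketene acetal of lactone 7 | CC[C@]1(C=C)C=C(O[Si](C)(C)C)O[C@@H]1O[C@H]2C[C@@H](C)CC[C@@H]2C(C)C | intermediate
7 | (4R,5S)-4-ethyl-5-(menthyloxy)-4-vinyldihydrofuran-2(3H)-one (vinyl trans to menthyloxy) | CC[C@]1(C=C)CC(=O)O[C@@H]1O[C@H]2C[C@@H](C)CC[C@@H]2C(C)C | intermediate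
8 | lithium enolate of lactone 7 | CC[C@]1(C=C)C=C(O[Li])O[C@@H]1O[C@H]2C[C@@H](C)CC[C@@H]2C(C)C | intermediate
9 | (4S,5S)-4-ethyl-3-methyl-5-(menthyloxy)-4-vinyldihydrofuran-2(3H)-one, C3 epimer mixture | CC[C@]1(C=C)C(C)C(=O)O[C@@H]1O[C@H]2C[C@@H](C)CC[C@@H]2C(C)C | intermediate
10 | ozonide of 9 (1,2,4-trioxolan-3-yl in place of vinyl) | CC[C@]1(C2OCOO2)C(C)C(=O)O[C@@H]1O[C@H]3C[C@@H](C)CC[C@@H]3C(C)C | intermediate
11 | (2S,3R)-3-ethyl-4-methyl-2-(menthyloxy)-5-oxotetrahydrofuran-3-carbaldehyde, C4 epimer mixture | CC[C@]1(C=O)C(C)C(=O)O[C@@H]1O[C@H]2C[C@@H](C)CC[C@@H]2C(C)C | intermediate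
12 | (4R,5S)-4-(2,2-dibromovinyl)-4-ethyl-3-methyl-5-(menthyloxy)dihydrofuran-2(3H)-one | CC[C@]1(C=C(Br)Br)C(C)C(=O)O[C@@H]1O[C@H]2C[C@@H](C)CC[C@@H]2C(C)C | intermediate
13 | (4R,5S)-4-[(Z)-2-bromoprop-1-enyl]-4-ethyl-3-methyl-5-(menthyloxy)dihydrofuran-2(3H)-one (Br cis to the ring carbon) | CC[C@]1(/C=C(\Br)C)C(C)C(=O)O[C@@H]1O[C@H]2C[C@@H](C)CC[C@@H]2C(C)C | intermediate
14 | (S,E)-pent-3-en-2-ol | C/C=C/[C@H](C)O | starting material
15 | (2S,3E)-pent-3-en-2-yl bromoacetate | BrCC(=O)O[C@@H](C)/C=C/C | intermediate
16 | Reformatsky reagent of 15, bromozinc (2S,3E)-pent-3-en-2-yl acetate | Br[Zn]CC(=O)O[C@@H](C)/C=C/C | intermediate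
17 | (2S,3E)-pent-3-en-2-yl (Z)-3-methyl-4-[lactone-4-yl]but-3-enoate (lactone as in 13, ester CH2 cis to the ring carbon) | CC[C@]1(/C=C(/C)CC(=O)O[C@@H](C)/C=C/C)C(C)C(=O)O[C@@H]1O[C@H]2C[C@@H](C)CC[C@@H]2C(C)C | intermediate
18 | trimethylsilyl ketene acetal of 17 (alkenyl group cis to OSiMe3) | CC[C@]1(/C=C(/C)\C=C(/O[Si](C)(C)C)O[C@@H](C)/C=C/C)C(C)C(=O)O[C@@H]1O[C@H]2C[C@@H](C)CC[C@@H]2C(C)C | intermediate
19 | trimethylsilyl ester of acid 20 | CC[C@]1(/C=C(/C)[C@H](C(=O)O[Si](C)(C)C)[C@H](C)/C=C/C)C(C)C(=O)O[C@@H]1O[C@H]2C[C@@H](C)CC[C@@H]2C(C)C | intermediate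
20 | (2R,3R,4E)-3-methyl-2-[(Z)-1-(lactone-4-yl)prop-1-en-2-yl]hex-4-enoic acid | CC[C@]1(/C=C(/C)[C@H](C(=O)O)[C@H](C)/C=C/C)C(C)C(=O)O[C@@H]1O[C@H]2C[C@@H](C)CC[C@@H]2C(C)C | intermediate
21 | acid chloride of 20 | CC[C@]1(/C=C(/C)[C@H](C(=O)Cl)[C@H](C)/C=C/C)C(C)C(=O)O[C@@H]1O[C@H]2C[C@@H](C)CC[C@@H]2C(C)C | intermediate
22 | isopropenyl ketone (C(=O)C(Me)=CH2 in place of CO2H of 20, same configuration) | CC[C@]1(/C=C(/C)[C@H](C(=O)C(C)=C)[C@H](C)/C=C/C)C(C)C(=O)O[C@@H]1O[C@H]2C[C@@H](C)CC[C@@H]2C(C)C | intermediate
23 | allylic alcohol from 22 (carbinol epimer mixture) | CC[C@]1(/C=C(/C)[C@H](C(O)C(C)=C)[C@H](C)/C=C/C)C(C)C(=O)O[C@@H]1O[C@H]2C[C@@H](C)CC[C@@H]2C(C)C | intermediate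
24 | methyl carbonate of 23 | CC[C@]1(/C=C(/C)[C@H](C(OC(=O)OC)C(C)=C)[C@H](C)/C=C/C)C(C)C(=O)O[C@@H]1O[C@H]2C[C@@H](C)CC[C@@H]2C(C)C | intermediate
25 | lithium lactone enolate of 24 | CC[C@]1(/C=C(/C)[C@H](C(OC(=O)OC)C(C)=C)[C@H](C)/C=C/C)C(C)=C(O[Li])O[C@@H]1O[C@H]2C[C@@H](C)CC[C@@H]2C(C)C | intermediate
26 | cis-fused γ-lactone acetal/cyclohexene: C1 (Et), C2=C3 (Me), C3a bearing (2R,3E)-pent-3-en-2-yl, C6a bearing isopropenyl (trans to the C3a group), C7 (Me) | CC[C@@]12C=C(C)[C@@H]([C@H](C)/C=C/C)[C@H](C(C)=C)[C@@]2(C)C(=O)O[C@@H]1O[C@H]3C[C@@H](C)CC[C@@H]3C(C)C | intermediate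
27 | menthyl lactone acetal of the trans-fused hydrindadiene core (all five ring stereocentres as in the target) | CC[C@@]12C=C(C)[C@H]3[C@H](C)C=C(C)[C@@H]3[C@@]2(C)C(=O)O[C@@H]1O[C@H]4C[C@@H](C)CC[C@@H]4C(C)C | intermediate
28 | formyl acid: target skeleton with CHO on C1 in place of the dienyl branch (in equilibrium with its cyclic hydroxy-lactone) | CC[C@]1(C=O)C=C(C)[C@H]2[C@H](C)C=C(C)[C@@H]2[C@@]1(C)C(=O)O | intermediate
29 | 2-(triphenylphosphoranylidene)propanal | CC(C=O)=P(c1ccccc1)(c1ccccc1)c1ccccc1 | starting material
30 | (E)-2-methyl enal acid: C1 bears (E)-CH=C(Me)CHO | CC[C@]1(/C=C(C)/C=O)C=C(C)[C@H]2[C@H](C)C=C(C)[C@@H]2[C@@]1(C)C(=O)O | intermediate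
31 | diethyl benzylphosphonate | CCOP(=O)(Cc1ccccc1)OCC | starting material
32 | CNP0103503.1 | CC[C@]1(/C=C(C)/C=C/c2ccccc2)C=C(C)[C@H]2[C@H](C)C=C(C)[C@@H]2[C@@]1(C)C(=O)O | target

**Step count and risks**

Total steps: 18. Longest linear sequence: 17 (steps 1–7 and 9–18; step 8 prepares the side reagent 15).

Steps most likely to fail:

1. Step 14. The ring closure may suffer from poor facial selectivity at the allyl terminus C6a, or C–C bond formation at the crowded quaternary enolate carbon may be outrun by proton transfer or β-hydride loss from the π-allyl intermediate. The fallback replaces the π-allyl chemistry by a metal-free intramolecular SN2′ displacement with a different stereodetermining transition state. It sets out from 23, which is treated with PBr3 (cat. pyridine, Et2O, −10 °C) so that the allylic bromides equilibrate to the transposed primary (E)-allylic bromide F4. KHMDS (THF, −78 to 0 °C) then makes the lactone enolate, which attacks C6a in a 6-exo SN2′ fashion with loss of bromide and formation of the isopropenyl group. The route is rejoined at 26.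

2. Step 3. The β,β-disubstituted butenolide may be too unreactive toward the vinyl copper species, so that 1,2-addition or simple recovery competes with formation of the quaternary carbon. The fallback builds the quaternary carbon with a sulfur-stabilized carbanion that also serves as a masked formyl group, which removes the ozonolysis. It sets out from 5, which receives bis(phenylthio)methyllithium (THF/HMPA, −78 °C) anti to the menthyloxy group, and the enolate is trapped with MeI to give the dithioacetal lactone F1. Alkylative dethioacetalization (MeI, CaCO3, aq. MeCN, 50 °C) gives the aldehyde, and the route is rejoined at 11.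

3. Step 9. Oxidative addition and transmetalation at the bromide cis to the quaternary carbon may be too slow, or zerovalent palladium may ionize the allylic ester of the zinc reagent. The fallback separates the C–C coupling from the introduction of the chiral allylic ester. It sets out from 13, which is coupled with commercial (2-tert-butoxy-2-oxoethyl)zinc bromide (Pd[P(tBu)3]2, THF) to give the tert-butyl ester F2. The tert-butyl group is removed (Me3SiOTf, 2,6-lutidine, CH2Cl2, 0 °C; then water) to give the β,γ-unsaturated acid F3, which is esterified with alcohol 14 (EDC·HCl, cat. DMAP, CH2Cl2, 0 °C). The route is rejoined at 17.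

**Further compounds**

F1 | step 3 | (4,5S)-4-[bis(phenylthio)methyl]-4-ethyl-3-methyl-5-(menthyloxy)dihydrofuran-2(3H)-one (dithioacetal trans to menthyloxy) | CC[C@]1(C(Sc2ccccc2)Sc2ccccc2)C(C)C(=O)O[C@@H]1O[C@H]3C[C@@H](C)CC[C@@H]3C(C)C
F2 | step 9 | tert-butyl (Z)-3-methyl-4-[lactone-4-yl]but-3-enoate (lactone as in 13) | CC[C@]1(/C=C(/C)CC(=O)OC(C)(C)C)C(C)C(=O)O[C@@H]1O[C@H]2C[C@@H](C)CC[C@@H]2C(C)C
F3 | step 9 | (Z)-3-methyl-4-[lactone-4-yl]but-3-enoic acid | CC[C@]1(/C=C(/C)CC(=O)O)C(C)C(=O)O[C@@H]1O[C@H]2C[C@@H](C)CC[C@@H]2C(C)C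
F4 | step 14 | transposed primary (E)-allylic bromide from 23 (C3a bears (E)-CH=C(Me)CH2Br) | CC[C@]1(/C=C(/C)[C@H](/C=C(\C)CBr)[C@H](C)/C=C/C)C(C)C(=O)O[C@@H]1O[C@H]2C[C@@H](C)CC[C@@H]2C(C)C
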